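**Plan**

Numbering: ring C1 (C=O), C2=C3, C4 (OAc), C5 (tertiary OH); side-chain carbinol carbon C1′; the target is (4R,5S,1′S).
Retrosynthetic cuts: (i) the C4–O(acetate) bond, made last with inversion from a cis-4,5-diol; (ii) the O1′-acetyl group and an isopropylidene bridge O4–CMe2–O5; (iii) the C5–C1′ bond, which leaves pentadecanal and the C5 enolate of a bicyclic cyclopentenone ketal.
Enabling feature: C5 is the α′-carbon of the C1 ketone and carries O5 next to O4 on C4, so O4 and O5 can be locked in a cis-fused 2,2-dimethyl-1,3-dioxolane on the cyclopent-2-enone ring; the bicyclo[3.3.0] enolate C1(OLi)=C5 then has one open (convex) face and a ring-fixed geometry.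
Forward order: no ring is built (the cyclopentenone comes intact from the chiral pool); the C15 chain is joined in step 1, then O1′ is acetylated, the ketal is removed and C4 is inverted with acetate.
Stereochemistry: C4 of the starting enone sets C5 (convex-face attack) and, through the chair transition state, C1′; C4 itself is finally inverted by SN2 to give the 4,5-trans pattern.

Key step: step 1

Assumption: the (3aS,6aS) antipode of the familiar isopropylidene-protected 4,5-dihydroxycyclopent-2-enone (compound 1) is taken to be purchasable as a catalogue chiral building block, as is pentadecanal.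

**Route**

Step 1
Reactants: 1 (3aS,6aS)-2,2-dimethyl-3a,6a-dihydro-4H-cyclopenta[d][1,3]dioxol-4-one; 2 pentadecanal
Product: 5 (3aS,6aS)-3a-[(1S)-1-hydroxypentadecyl]-2,2-dimethyl-3a,6a-dihydro-4H-cyclopenta[d][1,3]dioxol-4-one, via lithium enolate 3 (not isolated), via lithium aldolate 4 (not isolated)
Conditions: LDA (1.1 equiv), THF, −78 °C, 1 added dropwise; then 2 (1.2 equiv), −78 °C, 1 h; sat. aq NH4Cl at −78 °C
Reagents that add atoms: none
Why: LDA removes the only α′-hydrogen (C5–H) to give the cross-conjugated lithium enolate 3, in which loss of the C4 alkoxide is held back because it would create a 4π-antiaromatic cyclopentadienone, and 3 adds to pentadecanal through a closed Zimmerman–Traxler chair (lithium aldol addition). The closest known reaction type is the kinetic α′-aldol addition of lithium enolates of 4-oxygenated cyclopent-2-enones to aliphatic aldehydes, as used to attach prostanoid-type side chains. No ring is closed. C5 is controlled by the C4 stereocentre through the cis-fused dioxolane: O5 must stay on the concave face with O4, so the C–C bond can only form on the convex face, anti to the C4–O bond. C1′ is controlled by the ring-fixed enolate geometry (ring carbon C4 trans and O5 cis to the enolate oxygen): with the C14 chain equatorial in the chair the new hydroxyl ends anti to C4 and syn to O5, which is 1′S. The step needs α′- over γ-deprotonation and carbonyl addition over proton transfer or Michael self-addition, which kinetic conditions at −78 °C, slow addition of 1 to the base and a cold quench should secure.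

Step 2
Reactants: 5 (3aS,6aS)-3a-[(1S)-1-hydroxypentadecyl]-2,2-dimethyl-3a,6a-dihydro-4H-cyclopenta[d][1,3]dioxol-4-one
Product: 6 (1S)-1-[(3aS,6aS)-2,2-dimethyl-4-oxo-4,6a-dihydro-3aH-cyclopenta[d][1,3]dioxol-3a-yl]pentadecyl acetate
Conditions: Ac2O, pyridine, DMAP (cat.), CH2Cl2, 0 °C → rt
Reagents that add atoms: acetic anhydride, CC(=O)OC(C)=O
Why: DMAP-catalysed O-acylation (nucleophilic catalysis) of the only free hydroxyl should give the 1′-acetate without touching a stereocentre, because O4 and O5 are masked in the ketal and the mild base should not trigger retro-aldol cleavage of the C5-quaternary β-hydroxy ketone.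

Step 3
Reactants: 6 (1S)-1-[(3aS,6aS)-2,2-dimethyl-4-oxo-4,6a-dihydro-3aH-cyclopenta[d][1,3]dioxol-3a-yl]pentadecyl acetate
Product: 7 (1S)-1-[(1R,5S)-1,5-dihydroxy-2-oxocyclopent-3-en-1-yl]pentadecyl acetate
Conditions: CF3CO2H–H2O (4:1), 0 °C → rt, short reaction time
Reagents that add atoms: none
Why: Acid-catalysed ketal hydrolysis through the dimethyl oxocarbenium ion should free the cis-4,5-diol while the secondary acetate survives the short cold exposure, and C4 should neither ionise nor epimerise because its allyl cation would be a destabilised 4π oxocyclopentenyl cation.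

Step 4
Reactants: 7 (1S)-1-[(1R,5S)-1,5-dihydroxy-2-oxocyclopent-3-en-1-yl]pentadecyl acetate
Product: 9 (1S)-1-[(1S,5R)-5-(acetyloxy)-1-hydroxy-2-oxocyclopent-3-en-1-yl]pentadecyl acetate, via oxyphosphonium acetate 8 (not isolated)
Conditions: PPh3, DIAD, AcOH (3 equiv), toluene–THF, 0 °C → rt
Reagents that add atoms: acetic acid, CC(=O)O
Why: Mitsunobu esterification, a reaction type precedented for 4-hydroxycyclopent-2-enones, should activate the secondary allylic C4 hydroxyl as oxyphosphonium ion 8 and displace it by acetate in an SN2 step with inversion, which sets 4R and turns the cis-4,5-diol into the trans-4-acetoxy-5-hydroxy pattern, while the tertiary C5 hydroxyl (cis to the leaving group, so no epoxide can form) and the 1′-acetate stay in place.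

**Compound list**

1 | (3aS,6aS)-2,2-dimethyl-3a,6a-dihydro-4H-cyclopenta[d][1,3]dioxol-4-one | O=C1C=C[C@@H]2OC(C)(C)O[C@H]12 | starting material
2 | pentadecanal | CCCCCCCCCCCCCCC=O | starting material
3 | lithium (6aS)-2,2-dimethyl-6aH-cyclopenta[d][1,3]dioxol-4-olate (lithium enolate) | [Li+].[O-]C1=C2OC(C)(C)O[C@H]2C=C1 | intermediate
4 | lithium (1S)-1-[(3aS,6aS)-2,2-dimethyl-4-oxo-4,6a-dihydro-3aH-cyclopenta[d][1,3]dioxol-3a-yl]pentadecan-1-olate (lithium aldolate) | [Li+].CCCCCCCCCCCCCC[C@H]([O-])[C@]12OC(C)(C)O[C@H]1C=CC2=O | intermediate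
5 | (3aS,6aS)-3a-[(1S)-1-hydroxypentadecyl]-2,2-dimethyl-3a,6a-dihydro-4H-cyclopenta[d][1,3]dioxol-4-one | CCCCCCCCCCCCCC[C@H](O)[C@]12OC(C)(C)O[C@H]1C=CC2=O | intermediate
6 | (1S)-1-[(3aS,6aS)-2,2-dimethyl-4-oxo-4,6a-dihydro-3aH-cyclopenta[d][1,3]dioxol-3a-yl]pentadecyl acetate | CCCCCCCCCCCCCC[C@H](OC(C)=O)[C@]12OC(C)(C)O[C@H]1C=CC2=O | intermediate
7 | (1S)-1-[(1R,5S)-1,5-dihydroxy-2-oxocyclopent-3-en-1-yl]pentadecyl acetate (cis-4,5-diol) | CCCCCCCCCCCCCC[C@H](OC(C)=O)[C@@]1(O)C(=O)C=C[C@@H]1O | intermediate
8 | triphenyl{[(1S,5S)-5-[(1S)-1-(acetyloxy)pentadecyl]-5-hydroxy-4-oxocyclopent-2-en-1-yl]oxy}phosphonium acetate | CCCCCCCCCCCCCC[C@H](OC(C)=O)[C@@]1(O)C(=O)C=C[C@@H]1O[P+](c1ccccc1)(c1ccccc1)c1ccccc1.CC(=O)[O-] | intermediate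
9 | (1S)-1-[(1S,5R)-5-(acetyloxy)-1-hydroxy-2-oxocyclopent-3-en-1-yl]pentadecyl acetate | CCCCCCCCCCCCCC[C@H](OC(C)=O)[C@@]1(O)C(=O)C=C[C@H]1OC(C)=O | target

**Count and risks**

Total steps: 4. Longest linear sequence: 4 steps (1 → 5 → 6 → 7 → 9).

Most likely to fail, in this order:

Step 4. The bimolecular displacement at C4 may be slow, because the carbon is neopentyl-like and the acetate must approach on the face that carries the C5 side chain. The neighbouring 1′-acetoxy carbonyl may capture the oxyphosphonium ion instead (acyl scrambling, hydroxy acetates after work-up), or the cis-diol may be tied up as a dioxaphosphorane. The fallback avoids the inversion altogether; it sets out from 2 and rejoins the route at 9. Purchased (4S)-4-[(tert-butyldimethylsilyl)oxy]cyclopent-2-en-1-one F1 would be deprotonated with LDA at −78 °C and added to 2 to give aldol F2 (trans at C4/C5; the C5 and C1′ centres are erased in the next operation). Mesylation (MsCl, Et3N) to F3 and elimination with DBU should give the (E)-5-pentadecylidene dienone F4. OsO4 (cat.)/NMO should dihydroxylate the more electron-rich exocyclic alkene, syn and on the face anti to the silyloxy group, giving diol F5 with O5 trans to O4 and 1′S. HF·pyridine would give triol F6, and Ac2O/pyridine/DMAP should acetylate only the two secondary hydroxyls to give 9.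

Step 1. Simple diastereoselection at C1′ may be eroded by boat or open transition states of the lithium enolate. The strongly basic enolate may also fragment by loss of the C4 alkoxide, add in Michael fashion to unreacted 1, or be quenched by proton transfer from the enolisable aldehyde. The fallback replaces the preformed lithium enolate by soft enolisation and a covalent boron enolate; it sets out from 1 and 2 and rejoins at 5. Bu2BOTf and iPr2NEt in CH2Cl2 at −78 °C should convert 1 into the dibutylboron enolate F7 without any strong base. Addition of 2 should give the boron aldolate F8 through a tighter chair with the same facial and simple selectivity, and buffered H2O2/MeOH work-up would release 5.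

Step 2. The hindered β-hydroxy ketone may cleave by retro-aldol reaction under amine/DMAP catalysis, and acylation of a carbinol flanked by a quaternary centre may be slow. The fallback merges the acylation with the key step: the lithium aldolate 4 is acetylated in the aldol flask at −78 °C by adding acetic anhydride before the quench, so the free alcohol is never exposed to base. It sets out from 4 and rejoins at 6.

Further compounds
F1 | step 4 | (4S)-4-[(tert-butyldimethylsilyl)oxy]cyclopent-2-en-1-one | O=C1C=C[C@@H](O[Si](C)(C)C(C)(C)C)C1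
F2 | step 4 | (4R,5S)-4-[(tert-butyldimethylsilyl)oxy]-5-(1-hydroxypentadecyl)cyclopent-2-en-1-one (C1′ epimers) | CCCCCCCCCCCCCCC(O)[C@@H]1C(=O)C=C[C@H]1O[Si](C)(C)C(C)(C)C
F3 | step 4 | 1-[(1R,5R)-5-[(tert-butyldimethylsilyl)oxy]-2-oxocyclopent-3-en-1-yl]pentadecyl methanesulfonate (C1′ epimers) | CCCCCCCCCCCCCCC(OS(C)(=O)=O)[C@@H]1C(=O)C=C[C@H]1O[Si](C)(C)C(C)(C)C
F4 | step 4 | (4R,5E)-4-[(tert-butyldimethylsilyl)oxy]-5-pentadecylidenecyclopent-2-en-1-one | CCCCCCCCCCCCCC/C=C1/C(=O)C=C[C@H]1O[Si](C)(C)C(C)(C)C
F5 | step 4 | (4R,5S)-4-[(tert-butyldimethylsilyl)oxy]-5-hydroxy-5-[(1S)-1-hydroxypentadecyl]cyclopent-2-en-1-one | CCCCCCCCCCCCCC[C@H](O)[C@@]1(O)C(=O)C=C[C@H]1O[Si](C)(C)C(C)(C)C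
F6 | step 4 | (4R,5S)-4,5-dihydroxy-5-[(1S)-1-hydroxypentadecyl]cyclopent-2-en-1-one | CCCCCCCCCCCCCC[C@H](O)[C@@]1(O)C(=O)C=C[C@H]1O
F7 | step 1 | (6aS)-4-[(dibutylboranyl)oxy]-2,2-dimethyl-6aH-cyclopenta[d][1,3]dioxole (boron enolate) | CCCCB(CCCC)OC1=C2OC(C)(C)O[C@H]2C=C1
F8 | step 1 | (3aS,6aS)-3a-{(1S)-1-[(dibutylboranyl)oxy]pentadecyl}-2,2-dimethyl-3a,6a-dihydro-4H-cyclopenta[d][1,3]dioxol-4-one (boron aldolate) | CCCCCCCCCCCCCC[C@H](OB(CCCC)CCCC)[C@]12OC(C)(C)O[C@H]1C=CC2=O
F0 | step 2 | none | none
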